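**The vessel.** The closed, stirred vessel of the winter run held E and X at 40 °C and had been followed to 2.50 h, and I had to say what it would hold at 4.0 h and what each remedy would add in the 8.0 h after that.

common to all: E 1.5 M; X 2.25 M
- winter: temperature 40 °C; the very flask that is asked about, followed so far
- dusk: temperature 46 °C; run made earlier
- flask: temperature 40 °C; time 4.0 h

| winter: time / h | winter: Z / % | dusk: time / h | dusk: Z / % |
|---|---|---|---|
| 0.167 | 26.1 | 0.167 | 32.7 |
| 0.500 | 46.9 | 0.500 | 55.4 |
| 0.833 | 56.3 | 0.833 | 62.3 |
| 1.33 | 63.8 | 1.33 | 68.2 |
| 2.00 | 68.1 | 2.00 | 69.6 |
| 2.50 | 69.9 | 2.50 | 71.7 |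

(scatter of a reading: 0.5 percentage points)

1. Z, in percent of the E first charged, at 4.0 h
2. the remedy with the largest gain of Z, or "none" below 2 percentage points (alpha / delta / gamma / none)
3. Z present, in percent of the E first charged, after delta
4. Z present, in percent of the E first charged, after gamma

- alpha: at 4.0 h raise the temperature by 20 K, then wait 8.0 h
- delta: change nothing and wait 8.0 h more
- gamma: at 4.0 h take out 90 % of the L then present, then wait 8.0 h

- what is added takes up no volume worth counting

**The ceiling.** Both runs flattened, the last winter reading standing at 69.9 % and the last dusk reading at 71.7 %, although dusk ran at 46 °C, so I looked for a limit that held no temperature. I supposed that E + X → Z + L is followed at once by L binding a second X, so that each Z costs two X. That makes X the limiting reagent, though more X than E was charged. The two-X ceiling C, the X charge over twice the E charge, is the highest share of the charged E that can become Z while L stays bound, and here C = 75.0 %.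

**Waiting.** By hand, time leaves C where it is. The winter run still gained 1.8 percentage points between its last two readings, so I put Z at 4.0 h between 69.9 % and 75.0 %, and I expected delta to end near C.

**Heating.** C contains no temperature, and the first dusk reading of 32.7 % stood above the winter one of 26.1 %, so I took a rise of 20 K to reach the same ceiling sooner and to end level with delta.

**Removing L.** On my reckoning L stood bound to X, so taking out 90 % of the free L would leave that X bound and C unmoved, and gamma too would end near C, which made the three remedies a tie.

**The forecast.** The forecast, holding that “this looks like an equilibrium E + X ⇌ Z + L”, gave 71.5 % now, 72 % after delta and 86.5 % after gamma, and chose gamma.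

**The result.** The flask gave 72.0 % at 4.0 h, 74.8 % after delta and 75.1 % after gamma, beside a ceiling of 75.0 %, while alpha gained 6.2 points where C left 3 points, so alpha broke my tie. E + X → L + Z (k = 0.960 M⁻¹ h⁻¹, Ea = 60.0 kJ mol⁻¹); X + L ⇌ G, settled at all times (K = 2300 M⁻¹, ΔH = 10.0 kJ mol⁻¹); X ⇌ D (K = 1.40, k = 0.0620 h⁻¹, Ea = 108 kJ mol⁻¹, ΔH = −26.0 kJ mol⁻¹); (constants at 40 °C)

**The course.** In the flask, the step E + X → L + Z had 95 % of its turnover up to 4.0 h behind it at 2.00 h, with free X down to 6.24 % of its charge. At 4.00 h, with free X at 1.41 %, free L stood at 0.0146 M beside 1.07 M of bound G, and left alone the flask reached 0.118 M of free L by 40.0 h as Z passed C to 78.1 %. The neighbour flask with 0.90 M of X and the same E had a ceiling of 30.0 % and gave 30.3 % at 4.00 h.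

Readings and results were generated by integration for an exercise, and the scatter is random.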